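Atom and ring labels (pterocarpan numbering): ring A = C1–C4, C4a, C11b; ring B = O5, C6, C6a, C11a; ring C = the dihydrofuran with O11; ring D = the methoxyarene; ring E = the dimethyldihydropyran on C1 (oxygen) and C2 (CH2).
Cuts: (i) O11–C11a together with the C6a–H bond, back to an achiral 2'-hydroxyisoflav-3-ene. (ii) O5–C6 by retro-6π opening, back to an ortho-quinone methide of ring A. (iii) C11a–C6a, back to a ring A/E salicylaldehyde carbonate and a 1-arylvinyl Grignard reagent of ring D. (iv) Ring E, back to isoprene and a symmetric 4-O-silyl phloroglucinaldehyde.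
Enabling feature: C11b lies between O5 (on C4a) and the ring E oxygen (on C1), with a third oxygen on C3, so benzylic C11a readily becomes an ortho-quinone methide carbon. With C6a=C6 attached, O5=C4a–C11b=C11a–C6a=C6 is a 1-oxatriene whose electrocyclisation forms O5–C6 and ring B.
Forward order: ring E first, then union of the two halves with closure of ring B in one flask, then ring C.
Stereochemistry: both centres arise in the last step. A chiral Brønsted acid protonates one face of C6a, and O11 can then reach C11a only on the face that gives the cis fusion (6aS,11aS).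

Key step: step 7

Assumption: no firm model predicts the sense of induction of the chiral acid in step 9. The TRIP enantiomer is taken to be the one whose proton transfer favours the required face of C6a.

Step 1
Reactants: 1 2,4,6-trihydroxybenzaldehyde
Product: 2 2,6-dihydroxy-4-(triisopropylsilyloxy)benzaldehyde
Conditions: TIPSCl (1.0 equiv), imidazole, DMF, 0 °C
Reagents that add atoms: triisopropylsilyl chloride, CC(C)[Si](Cl)(C(C)C)C(C)C
Why: Selective phenol silylation: the 4-OH is the most acidic hydroxyl and the only one neither flanked by nor hydrogen-bonded to the formyl group, so one equivalent of the bulky chloride should cap it and leave a symmetric diol whose two ortho OH/CH pairs are equivalent.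

Step 2
Reactants: 2 2,6-dihydroxy-4-(triisopropylsilyloxy)benzaldehyde; 3 isoprene
Product: 4 7-hydroxy-2,2-dimethyl-5-(triisopropylsilyloxy)chroman-8-carbaldehyde
Conditions: Amberlyst 15, THF–heptane, 60 °C, sealed vessel, isoprene 1.1 equiv
Reagents that add atoms: none
Why: Acid-catalysed Friedel–Crafts prenylation at the ring CH between OH and OTIPS, followed by Markovnikov hydroalkoxylation of the prenyl double bond by the adjacent free OH, closes ring E, and because O4 is blocked and the two halves of 2 are equivalent only this chroman regioisomer can form.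

Step 3
Reactants: 4 7-hydroxy-2,2-dimethyl-5-(triisopropylsilyloxy)chroman-8-carbaldehyde
Product: 5 tert-butyl [8-formyl-2,2-dimethyl-5-(triisopropylsilyloxy)chroman-7-yl] carbonate
Conditions: Boc2O, i-Pr2NEt, DMAP (cat.), THF, 0 °C to rt
Reagents that add atoms: di-tert-butyl dicarbonate, CC(C)(C)OC(=O)OC(=O)OC(C)(C)C
Why: DMAP-catalysed O-acylation of the chelated phenol installs the group that migrates and then leaves in step 7.

Step 4
Reactants: 6 paeonol (1-(2-hydroxy-4-methoxyphenyl)ethanone)
Product: 7 1-[4-methoxy-2-(triisopropylsilyloxy)phenyl]ethanone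
Conditions: TIPSOTf, 2,6-lutidine, CH2Cl2, 0 °C to rt
Reagents that add atoms: triisopropylsilyl triflate, CC(C)[Si](OS(=O)(=O)C(F)(F)F)(C(C)C)C(C)C
Why: The silyl triflate is reactive enough to silylate the ketone-chelated phenol, and the bulky TIPS ether should withstand steps 5 to 7.

Step 5
Reactants: 7 1-[4-methoxy-2-(triisopropylsilyloxy)phenyl]ethanone
Product: 8 hydrazone of 7
Conditions: N2H4·H2O (excess), Et3N, EtOH, 80 °C
Reagents that add atoms: hydrazine, NN
Why: Condensation of the ketone with hydrazine gives the hydrazone, and the excess of hydrazine suppresses azine formation.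

Step 6
Reactants: 8 hydrazone of 7
Product: 9 [2-(1-iodovinyl)-5-methoxyphenoxy]triisopropylsilane
Conditions: I2, 1,1,3,3-tetramethylguanidine, THF, 0 °C to rt
Reagents that add atoms: iodine, II
Why: Barton vinyl iodide synthesis: iodine oxidises the hydrazone to the diazoalkane, then iodination and loss of N2 give an α-iodo cation that loses a methyl proton to the guanidine base, which leaves the 1-iodoalkene.

Step 7
Reactants: 9 [2-(1-iodovinyl)-5-methoxyphenoxy]triisopropylsilane; 5 tert-butyl [8-formyl-2,2-dimethyl-5-(triisopropylsilyloxy)chroman-7-yl] carbonate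
Product: 14 9-[4-methoxy-2-(triisopropylsilyloxy)phenyl]-2,2-dimethyl-5-(triisopropylsilyloxy)-3,4-dihydro-2H,8H-pyrano[2,3-f]chromene (bis-silylated isoflav-3-ene), via alkenyl Grignard reagent 10 (not isolated), via magnesium alkoxide 11 (not isolated), via migrated carbonate 12 (not isolated), via ortho-quinone methide 13 (not isolated)
Conditions: 9, i-PrMgCl·LiCl (1.0 equiv), THF, −20 to 0 °C; then 5 (1.0 equiv), −78 °C to rt; aq NH4Cl
Reagents that add atoms: isopropylmagnesium chloride, CC(C)[Mg]Cl (supplies the MgCl of 10 to 12; no atom of it stays in 14)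
Why: Iodine–magnesium exchange gives 10, which adds to the formyl group of 5 (C11a–C6a bond); alkoxide 11 takes over the neighbouring Boc group through a six-membered transition state, and phenoxide 12 expels tert-butyl carbonate by 1,4-elimination to give ortho-quinone methide 13. In 13 the atoms O5=C4a–C11b=C11a–C6a=C6 form a 1-oxatriene that closes ring B by a thermal disrotatory oxa-6π electrocyclisation, O5 bonding to the terminal CH2 (C6), driven by the return of aromaticity to ring A. The closest known reaction types are the anionic generation of ortho-quinone methides from ortho-OBoc salicylaldehydes with organomagnesium reagents and the electrocyclisation of alkenyl ortho-quinone methides to 2H-chromenes. No stereocentre remains in 14 (the carbinol centre of 11 and 12 is erased in 13), and the step leaves the C6a=C11a double bond as the handle for step 9. The step needs 1,2-addition to the aldehyde rather than attack on the carbonate (secured by the much higher electrophilicity of CHO at −78 °C and by one equivalent of 10, which is used up before 13 forms on warming) and closure through O5 alone (the other ortho oxygen is tied up in ring E, and O3 and O11 are silylated, so O11 cannot add to C11a). Only the Z isomer of 13 can close, but E and Z should interconvert readily through the zwitterionic form stabilised by the donor oxygens on C1 and C3, so all material should drain through the fast unimolecular closure before external nucleophiles add, and magnesium rather than lithium in 10 suppresses 1,4 O-to-C silyl migration.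

Step 8
Reactants: 14 bis-silylated isoflav-3-ene
Product: 15 9-(2-hydroxy-4-methoxyphenyl)-2,2-dimethyl-3,4-dihydro-2H,8H-pyrano[2,3-f]chromen-5-ol (2'-hydroxyisoflav-3-ene)
Conditions: TBAF (2.2 equiv), AcOH (2.2 equiv), THF, 0 °C; pH 7 buffer work-up, Et3N-deactivated silica, used directly
Reagents that add atoms: none
Why: Fluoride cleaves both aryl silyl ethers, and the acetate buffer with a neutral work-up keeps the medium from triggering a racemic cyclisation of the acid-labile ene-phenol.

Step 9
Reactants: 15 2'-hydroxyisoflav-3-ene
Product: 17 (6aS,11aS)-3-hydroxy-9-methoxypterocarpan with a 2,2-dimethyl-3,4-dihydro-2H-pyran ring fused to C1 (oxygen) and C2 (CH2), via benzylic cation 16 (not isolated)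
Conditions: TRIP [3,3'-bis(2,4,6-triisopropylphenyl)-1,1'-binaphthyl-2,2'-diyl hydrogen phosphate] (10 mol %, the enantiomer that delivers the (6aS,11aS)-pterocarpan), toluene, 4 Å MS, −20 °C
Reagents that add atoms: none
Why: Proposed new method: the chiral phosphoric acid, held by a hydrogen bond from its P=O to the 2'-OH next to C6a, should deliver its proton to one face of C6a, which is the more nucleophilic alkene carbon because ring A (three oxygen donors, kept coplanar with C11a=C6a by ring B) pushes electron density onto it; cation 16 at C11a stays paired with the chiral phosphate and is captured at once by O11 in a 5-exo-trig closure that for geometric reasons can give only the cis-fused ring C, so C6a is set by the catalyst and C11a by C6a; the closest known reaction types are the racemic acid-induced cyclisation of 2'-hydroxyisoflav-3-enes to pterocarpans, chiral Brønsted acid catalysed intramolecular hydroalkoxylation of alkenes, and the protonation of hydroxystyrenes to quinone methides by chiral phosphoric acids, but an enantioselective protonation–cyclisation of an isoflavene has not been shown.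

Compound list
1 | 2,4,6-trihydroxybenzaldehyde | O=Cc1c(O)cc(O)cc1O | starting material
2 | 2,6-dihydroxy-4-(triisopropylsilyloxy)benzaldehyde | O=Cc1c(O)cc(O[Si](C(C)C)(C(C)C)C(C)C)cc1O | intermediate
3 | isoprene | C=CC(C)=C | starting material
4 | 7-hydroxy-2,2-dimethyl-5-(triisopropylsilyloxy)chroman-8-carbaldehyde | CC1(C)CCc2c(O[Si](C(C)C)(C(C)C)C(C)C)cc(O)c(C=O)c2O1 | intermediate
5 | tert-butyl [8-formyl-2,2-dimethyl-5-(triisopropylsilyloxy)chroman-7-yl] carbonate | CC1(C)CCc2c(O[Si](C(C)C)(C(C)C)C(C)C)cc(OC(=O)OC(C)(C)C)c(C=O)c2O1 | intermediate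
6 | paeonol, 1-(2-hydroxy-4-methoxyphenyl)ethanone | CC(=O)c1ccc(OC)cc1O | starting material
7 | 1-[4-methoxy-2-(triisopropylsilyloxy)phenyl]ethanone | CC(=O)c1ccc(OC)cc1O[Si](C(C)C)(C(C)C)C(C)C | intermediate
8 | hydrazone of 7 (C=N geometry of no consequence) | CC(=NN)c1ccc(OC)cc1O[Si](C(C)C)(C(C)C)C(C)C | intermediate
9 | [2-(1-iodovinyl)-5-methoxyphenoxy]triisopropylsilane | C=C(I)c1ccc(OC)cc1O[Si](C(C)C)(C(C)C)C(C)C | intermediate
10 | 1-[4-methoxy-2-(triisopropylsilyloxy)phenyl]vinylmagnesium chloride | C=C([Mg]Cl)c1ccc(OC)cc1O[Si](C(C)C)(C(C)C)C(C)C | intermediate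
11 | chloromagnesium alkoxide of the 1-(7-OBoc-chroman-8-yl)-2-arylprop-2-en-1-ol (racemic) | C=C(c1ccc(OC)cc1O[Si](C(C)C)(C(C)C)C(C)C)C(O[Mg]Cl)c1c(OC(=O)OC(C)(C)C)cc(O[Si](C(C)C)(C(C)C)C(C)C)c2c1OC(C)(C)CC2 | intermediate
12 | chloromagnesium phenoxide carrying the allylic tert-butyl carbonate (racemic) | C=C(c1ccc(OC)cc1O[Si](C(C)C)(C(C)C)C(C)C)C(OC(=O)OC(C)(C)C)c1c(O[Mg]Cl)cc(O[Si](C(C)C)(C(C)C)C(C)C)c2c1OC(C)(C)CC2 | intermediate
13 | 8-{(Z)-2-[4-methoxy-2-(triisopropylsilyloxy)phenyl]prop-2-en-1-ylidene}-2,2-dimethyl-5-(triisopropylsilyloxy)-3,4-dihydro-2H-chromen-7(8H)-one (ortho-quinone methide) | C=C(c1ccc(OC)cc1O[Si](C(C)C)(C(C)C)C(C)C)/C=C1\C(=O)C=C(O[Si](C(C)C)(C(C)C)C(C)C)C2=C1OC(C)(C)CC2 | intermediate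
14 | 9-[4-methoxy-2-(triisopropylsilyloxy)phenyl]-2,2-dimethyl-5-(triisopropylsilyloxy)-3,4-dihydro-2H,8H-pyrano[2,3-f]chromene | COc1ccc(C2=Cc3c(cc(O[Si](C(C)C)(C(C)C)C(C)C)c4c3OC(C)(C)CC4)OC2)c(O[Si](C(C)C)(C(C)C)C(C)C)c1 | intermediate
15 | 9-(2-hydroxy-4-methoxyphenyl)-2,2-dimethyl-3,4-dihydro-2H,8H-pyrano[2,3-f]chromen-5-ol | COc1ccc(C2=Cc3c(cc(O)c4c3OC(C)(C)CC4)OC2)c(O)c1 | intermediate
16 | C11a benzylic cation with (S)-configured C6a, ion pair with the chiral phosphate | COc1ccc([C@H]2COc3cc(O)c4c(c3[CH+]2)OC(C)(C)CC4)c(O)c1 | intermediate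
17 | (6aS,11aS)-3-hydroxy-9-methoxypterocarpan with the 2,2-dimethyldihydropyran ring on C1 (O) and C2 (CH2) | COc1ccc2c(c1)O[C@@H]1c3c(cc(O)c4c3OC(C)(C)CC4)OC[C@H]21 | target

Total step count: 9. Longest linear sequence: 6 steps (1, 2, 3, 7, 8, 9 or 4, 5, 6, 7, 8, 9).

Steps most likely to fail

Step 9 (Proposed new method).
- What may go wrong:
  - weak facial discrimination in the proton transfer;
  - uncatalysed background cyclisation;
  - proton transfer to C11a instead of C6a, with migration of the double bond toward C6 and acetal formation by the 2'-OH;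
  - erosion of the enantiomeric purity by reversible ring opening and loss of the C6a proton.
- Fallback with known chemistry, from 14 back to 17: asymmetric hydroboration of 14 with IpcBH2 made from (+)-α-pinene (THF, −25 °C) followed by NaBO3·4H2O should give the bis-silylated (3S,4R)-trans-isoflavan-4-ol F1. This is a syn addition with boron at the less substituted C11a, and the sense is expected by analogy with 1-arylcycloalkenes. TBAF/AcOH then frees the (3S,4R)-triol F2. Mitsunobu cyclodehydration (PPh3, DIAD, THF, 0 °C) closes ring C through the 2'-OH with inversion at C11a to give 17.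

Step 7.
- What may go wrong:
  - slow addition to the doubly ortho-substituted aldehyde;
  - attack of the Grignard reagent on the carbonate;
  - capture or dimerisation of the quinone methide before it closes.
- Fallback, from 9 and 4 back to 14: reagent 10 made from 9 is quenched with B(OMe)3 and hydrolysed to the alkenylboronic acid F3. A Petasis borono-Mannich reaction of F3 with the free salicylaldehyde 4 and dibenzylamine (dioxane, 90 °C) gives the allylic aminophenol F4. On continued heating F4 loses dibenzylamine to give 13, which closes to 14 without any strongly basic organometallic reagent meeting an acyl group.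

Step 2.
- What may go wrong:
  - a second annulation at the remaining OH/CH pair;
  - acid-induced loss of the silyl group, which would open the way to the regioisomeric ring closure.
- Fallback, from 2 back to 4: condensation of 2 with 3-methylbut-2-enal (ethylenediammonium diacetate, toluene, 110 °C) proceeds through aldol-type C-alkylation, dehydration and oxa-6π closure to the 2H-chromene aldehyde F5. Hydrogenation of the pyran double bond (H2, Pd/C, EtOAc) then gives 4.

Further compounds
F1 | step 9 | (3S,4R)-trans-isoflavan-4-ol, bis-TIPS ether (C11a-OH trans to ring D) | COc1ccc([C@H]2COc3cc(O[Si](C(C)C)(C(C)C)C(C)C)c4c(c3[C@@H]2O)OC(C)(C)CC4)c(O[Si](C(C)C)(C(C)C)C(C)C)c1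
F2 | step 9 | (3S,4R)-trans-isoflavan-4-ol with free 7-OH and 2'-OH | COc1ccc([C@H]2COc3cc(O)c4c(c3[C@@H]2O)OC(C)(C)CC4)c(O)c1
F3 | step 7 | {1-[4-methoxy-2-(triisopropylsilyloxy)phenyl]vinyl}boronic acid | C=C(B(O)O)c1ccc(OC)cc1O[Si](C(C)C)(C(C)C)C(C)C
F4 | step 7 | 8-{1-(dibenzylamino)-2-[4-methoxy-2-(triisopropylsilyloxy)phenyl]prop-2-en-1-yl}-2,2-dimethyl-5-(triisopropylsilyloxy)chroman-7-ol (racemic) | C=C(c1ccc(OC)cc1O[Si](C(C)C)(C(C)C)C(C)C)C(N(Cc1ccccc1)Cc1ccccc1)c1c(O)cc(O[Si](C(C)C)(C(C)C)C(C)C)c2c1OC(C)(C)CC2
F5 | step 2 | 7-hydroxy-2,2-dimethyl-5-(triisopropylsilyloxy)-2H-chromene-8-carbaldehyde | CC1(C)C=Cc2c(O[Si](C(C)C)(C(C)C)C(C)C)cc(O)c(C=O)c2O1
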